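**Retrosynthetic overview**
1. The strategy rests on the chain C17=C15–C1–C2–C3(O). It comprises the exo-methylene of the seven-membered lactone (C15–C16–O–C12–C13–C14–C1), the ring-fusion carbon C1, and the C3 carbinol of the 14-membered carbocycle. This is the pattern left by an Alder-ene reaction between a C15≡C17 alkynoate and a C1=C2 alkene that gives up the C3 carbinol hydrogen.
2. Target 27 comes from CBS reduction of 3-ketone 26, and 26 comes from the ruthenium-catalysed transannular cycloisomerisation of the monocyclic C12 propiolate 24.
3. 24 comes from C12 acylation and desilylation of macrocycle 20. 20 comes from RCM at C1=C2 of tetraene 19, and 19 from a Pd allyl–vinyl coupling (C5–C6) of 9 with 18.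
4. 9 (C6–C14, C1) comes from farnesyl acetate by terminal cleavage, methylenation, ent-Shi epoxidation at C11=C12 (the allylic acetate switches off C7=C8), hydrolysis inverting C12, and C11 acetylation. 18 (C2–C5) comes from propargyl alcohol and vinylmagnesium bromide.
5. Ring order: the 14-membered carbocycle forms first (step 14) and the seven-membered lactone second (step 17).

Key step: step 17

Remarks on the chemistry:
- Atoms are cited in cembrane numbering.
- C3 comes from racemic 15 and is carried as both epimers from 19 to 24, so the SMILES leave C3 undefined there. The centre is erased in step 17 and set in step 18.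
- The ent-Shi ketone (L-fructose series, made from L-sorbose) is taken as purchasable.

**Step 1**
Reactants: 1 (2E,6E)-farnesyl acetate
Product: 2 (2E,6E)-10-bromo-11-hydroxy-3,7,11-trimethyldodeca-2,6-dien-1-yl acetate (racemic at C10)
Conditions: NBS (1.05 equiv), THF/H2O, 0 °C
Reagents that add atoms: N-bromosuccinimide, O=C1CCC(=O)N1Br; water, O
Why: Bromohydrin formation in aqueous medium should pick the exposed, most electron-rich terminal isopropylidene alkene, with water opening the bromonium ion at the tertiary carbon; the racemic centre is lost in step 3.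

**Step 2**
Reactants: 2 bromohydrin
Product: 3 (2E,6E)-10,11-epoxy-3,7,11-trimethyldodeca-2,6-dien-1-yl acetate (racemic)
Conditions: DBU (1.5 equiv), THF, 0 °C to rt
Reagents that add atoms: none
Why: This is an intramolecular Williamson-type SN2 closure of the bromohydrin, and the non-nucleophilic amidine base is used instead of K2CO3/MeOH so that the allylic acetate is kept.

**Step 3**
Reactants: 3 terminal epoxide
Product: 5 (2E,6E)-3,7-dimethyl-10-oxodeca-2,6-dien-1-yl acetate, via (2E,6E)-10,11-dihydroxy-3,7,11-trimethyldodeca-2,6-dien-1-yl acetate 4 (not isolated)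
Conditions: H5IO6 (1.2 equiv), THF/Et2O, 0 °C
Reagents that add atoms: none
Why: Periodic acid opens the epoxide to the glycol and cleaves it in the same flask (Malaprade cleavage), while the trisubstituted alkenes and the acetate are inert.

**Step 4**
Reactants: 5 aldehyde
Product: 6 (2E,6E)-3,7-dimethylundeca-2,6,10-trien-1-yl acetate
Conditions: Ph3PCH3Br (1.1 equiv), KHMDS (1.05 equiv), THF, −78 to 0 °C
Reagents that add atoms: methyltriphenylphosphonium bromide, C[P+](c1ccccc1)(c1ccccc1)c1ccccc1.[Br-]
Why: In this Wittig methylenation, a near-stoichiometric amount of ylide at low temperature reacts with the aldehyde far faster than with the acetate.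

**Step 5**
Reactants: 6 triene acetate
Product: 7 (2E,6S,7S)-6,7-epoxy-3,7-dimethylundeca-2,10-dien-1-yl acetate
Conditions: ent-Shi ketone (30 mol %), Oxone, K2CO3, Bu4NHSO4, MeCN/DMM, aq. Na2B4O7–EDTA buffer (pH 10.5), 0 °C
Reagents that add atoms: Oxone (potassium peroxymonosulfate), [K+].[O-]S(=O)(=O)OO
Why: In this Shi epoxidation the chiral dioxirane should take only C11=C12, because C7=C8 is deactivated by its allylic acetate and the monosubstituted vinyl group is a poor substrate; the L-series ketone delivers oxygen to the face that gives the (S,S)-epoxide through the spiro transition state.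

**Step 6**
Reactants: 7 epoxide
Product: 8 (2E,6S,7R)-6,7-dihydroxy-3,7-dimethylundeca-2,10-dien-1-yl acetate
Conditions: HClO4 (cat.), THF/H2O, 0 °C
Reagents that add atoms: water, O
Why: In this acid-catalysed borderline-SN2 epoxide hydrolysis, water attacks the tertiary carbon C12 from the rear, so C12 is inverted to R and C11 keeps S, giving the anti diol that syn dihydroxylation of the E-alkene cannot give.

**Step 7**
Reactants: 8 diol
Product: 9 (2E,6S,7R)-7-hydroxy-3,7-dimethylundeca-2,10-diene-1,6-diyl diacetate
Conditions: Ac2O (1.2 equiv), pyridine, DMAP (cat.), CH2Cl2, 0 °C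
Reagents that add atoms: acetic anhydride, CC(=O)OC(C)=O
Why: Under these mild nucleophilic-catalysis conditions only the secondary C11 hydroxyl is acetylated and the tertiary C12 hydroxyl stays free.

**Step 8**
Reactants: 10 propargyl alcohol
Product: 12 (E)-3-iodo-2-methylprop-2-en-1-ol, via the (E)-alkenylalane O-aluminate 11 (not isolated)
Conditions: Me3Al (3 equiv), Cp2ZrCl2 (25 mol %), CH2Cl2, 0 °C to rt; then I2, THF, −30 °C
Reagents that add atoms: trimethylaluminium, C[Al](C)C; iodine, II
Why: Negishi zirconium-catalysed carboalumination adds methyl and aluminium syn with methyl on the internal carbon, and iodinolysis with retention fixes the E geometry of the future C4=C5.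

**Step 9**
Reactants: 12 iodo alcohol
Product: 13 (E)-3-iodo-2-methylprop-2-enal
Conditions: MnO2 (excess), CH2Cl2, rt, dark
Reagents that add atoms: none
Why: MnO2 oxidation of an allylic alcohol stops at the enal and leaves the alkenyl iodide and its geometry untouched.

**Step 10**
Reactants: 13 iodo enal; 14 vinylmagnesium bromide
Product: 15 (1E)-1-iodo-2-methylpenta-1,4-dien-3-ol (racemic)
Conditions: THF, −78 °C; then aq. NH4Cl
Reagents that add atoms: none
Why: Grignard 1,2-addition to the enal is much faster at −78 °C than iodine–magnesium exchange, and no control at C3 is needed because this centre becomes a ketone in step 17.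

**Step 11**
Reactants: 15 dienol
Product: 16 triethyl{[(1E)-1-iodo-2-methylpenta-1,4-dien-3-yl]oxy}silane (racemic)
Conditions: TESCl, imidazole, CH2Cl2, 0 °C
Reagents that add atoms: chlorotriethylsilane, CC[Si](Cl)(CC)CC
Why: Standard silylation masks C3–OH so that it can later be told apart from the C12 hydroxyl and released under buffered fluoride.

**Step 12**
Reactants: 16 iodide
Product: 18 triethyl{[(1E)-2-methyl-1-(tributylstannyl)penta-1,4-dien-3-yl]oxy}silane (racemic), via the (E)-alkenyllithium 17 (not isolated)
Conditions: t-BuLi (2.1 equiv), Et2O, −78 °C; then Bu3SnCl, −78 °C to rt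
Reagents that add atoms: tributyltin chloride, CCCC[Sn](Cl)(CCCC)CCCC
Why: Iodine–lithium exchange and stannylation both proceed with retention, and lithium stands trans to the C3 silyl ether, so silyl migration from oxygen to carbon is not possible.

**Step 13**
Reactants: 9 hydroxy diacetate; 18 alkenylstannane
Product: 19 (4E,7E,11S,12R)-12-hydroxy-4,8,12-trimethyl-3-(triethylsilyloxy)hexadeca-1,4,7,15-tetraen-11-yl acetate (both C3 epimers)
Conditions: Pd(dba)2 (5 mol %), LiCl (3 equiv), DMF, rt to 40 °C
Reagents that add atoms: none
Why: In this Stille-type allyl–vinyl coupling of an allylic acetate, Pd(0) ionises only the primary allylic acetate (the C11 alkyl acetate is inert), and the π-allyl complex couples at its primary terminus C6 with retention of both alkene geometries, giving the E,E skipped diene; the free tertiary alcohol is tolerated.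

**Step 14**
Reactants: 19 tetraene
Product: 20 (1E,4E,7E,11S,12R)-12-hydroxy-4,8,12-trimethyl-3-(triethylsilyloxy)cyclotetradeca-1,4,7-trien-11-yl acetate (cembrane numbering, both C3 epimers)
Conditions: Grubbs second-generation catalyst (10 mol %), 1,4-benzoquinone (20 mol %), toluene, 1 mM, 80 °C
Reagents that add atoms: none
Why: In this ring-closing metathesis the catalyst should load on the unhindered C1 vinyl group and close on the vinyl carbinol ether, the trisubstituted alkenes stay out (a six-membered ring through C2/C7 would need a trans C4=C5 inside it), and reversible metathesis next to the branched C3 should favour the E-alkene; any Z isomer is removed by chromatography.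

**Step 15**
Reactants: 20 macrocyclic tertiary alcohol; 21 3-(trimethylsilyl)propynoic acid
Product: 23 C12 3-(trimethylsilyl)propynoate of 20 (both C3 epimers), via 3-(trimethylsilyl)propynoyl chloride 22 (not isolated)
Conditions: 21, (COCl)2, DMF (cat.), CH2Cl2, 0 °C to rt, concentrate; then 20, DMAP (3 equiv), CH2Cl2, 0 to 35 °C
Reagents that add atoms: none
Why: This is a DMAP-promoted acylation with an acid chloride; the rod-shaped alkynoyl group is the slimmest acyl donor for a tertiary carbinol, and the silyl cap blocks conjugate addition of DMAP, which spoils direct carbodiimide couplings of propiolic acid with slow alcohols.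

**Step 16**
Reactants: 23 bis-silylated ester
Product: 24 (1E,4E,7E,11S,12R)-11-acetoxy-3-hydroxy-4,8,12-trimethylcyclotetradeca-1,4,7-trien-12-yl propynoate (both C3 epimers)
Conditions: TBAF/AcOH (1:1.2, 2.5 equiv), THF, 0 °C to rt
Reagents that add atoms: none
Why: Buffered fluoride cleaves the activated alkynyl C–Si bond and the O–TES ether in one operation, and the acetic acid buffer keeps the esters, the terminal alkynoate and the acid-sensitive doubly allylic alcohol intact.

**Step 17**
Reactants: 24 macrocyclic propiolate
Product: 26 3-oxo analogue of the target, (1R,11S,12R), via the C2=C3 dienol 25 (not isolated)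
Conditions: [CpRu(MeCN)3]PF6 (10–20 mol %), acetone, 5 mM, rt to 50 °C
Reagents that add atoms: none
Why: Proposed new method: cationic CpRu binds the alkynoate and the C1=C2 alkene and couples them oxidatively to a ruthenacyclopentene (new C15–C1 bond, Ru on C17 and C2); only the exocyclic C3–H can reach the metal for β-hydride elimination because C1–H is locked inside the metallacycle, and reductive elimination then places hydrogen on C17 and releases dienol 25, which tautomerises to enone 26. The closest known reaction types are the ruthenium-catalysed Alder-ene coupling of alkynes with allylic alcohols to γ,δ-unsaturated ketones and the cycloisomerisation of 1,6- and 1,7-enynes, alkynoates included, to five- and six-membered rings, whereas a 1,8-enyne closing a seven-membered lactone across a macrocycle has not been shown. The lactone ring C15–C16–O–C12–C13–C14–C1 closes in the 7-exo mode with respect to the alkene and needs the less favoured E rotamer of the ester, a penalty that the tertiary C12 alkyl group lowers and that the macrocycle offsets by already holding C1 close to C12. C1 is set relative to C12 by a chair-like seven-membered closure in which C11 (on C12) and C2 (on C1) are both pseudo-equatorial, which keeps the anti–gauche–anti path C11–C12–C13–C14–C1–C2 of the macrocycle and leads to the 1,4-trans relation, that is 1R. The step needs chemoselectivity for C1=C2, secured because the trisubstituted C4=C5 and C7=C8 alkenes do not engage CpRu productively, and it needs the coupling to outrun redox isomerisation and ionisation of the doubly allylic alcohol, for which neutral acetone, high dilution and the lowest workable temperature are chosen. Both C3 epimers should converge on 26, since they differ only in the geometry of the transient enol.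

**Step 18**
Reactants: 26 enone
Product: 27 target, (1R,3R,11S,12R)
Conditions: (S)-Me-CBS (30 mol %), catecholborane (1.8 equiv), toluene/CH2Cl2, −78 °C; aqueous work-up
Reagents that add atoms: none
Why: In this CBS reduction the α-methylalkenyl arm (C4) acts as the large group and C2H2 as the small one, so the (S)-catalyst should deliver hydride to the face that gives 3R, and catecholborane at −78 °C neither hydroborates the alkenes nor reduces the α-methylene lactone or the acetate.

**Compound list**
1 | (2E,6E)-farnesyl acetate | CC(C)=CCC/C(C)=C/CC/C(C)=C/COC(C)=O | starting material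
2 | (2E,6E)-10-bromo-11-hydroxy-3,7,11-trimethyldodeca-2,6-dien-1-yl acetate (racemic) | CC(C)(O)C(Br)CC/C(C)=C/CC/C(C)=C/COC(C)=O | intermediate
3 | (2E,6E)-10,11-epoxy-3,7,11-trimethyldodeca-2,6-dien-1-yl acetate (racemic) | CC1(C)OC1CC/C(C)=C/CC/C(C)=C/COC(C)=O | intermediate
4 | (2E,6E)-10,11-dihydroxy-3,7,11-trimethyldodeca-2,6-dien-1-yl acetate (not isolated) | CC(C)(O)C(O)CC/C(C)=C/CC/C(C)=C/COC(C)=O | intermediate
5 | (2E,6E)-3,7-dimethyl-10-oxodeca-2,6-dien-1-yl acetate | O=CCC/C(C)=C/CC/C(C)=C/COC(C)=O | intermediate
6 | (2E,6E)-3,7-dimethylundeca-2,6,10-trien-1-yl acetate | C=CCC/C(C)=C/CC/C(C)=C/COC(C)=O | intermediate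
7 | (2E,6S,7S)-6,7-epoxy-3,7-dimethylundeca-2,10-dien-1-yl acetate | C=CCC[C@]1(C)O[C@H]1CC/C(C)=C/COC(C)=O | intermediate
8 | (2E,6S,7R)-6,7-dihydroxy-3,7-dimethylundeca-2,10-dien-1-yl acetate | C=CCC[C@@](C)(O)[C@@H](O)CC/C(C)=C/COC(C)=O | intermediate
9 | (2E,6S,7R)-7-hydroxy-3,7-dimethylundeca-2,10-diene-1,6-diyl diacetate | C=CCC[C@@](C)(O)[C@@H](OC(C)=O)CC/C(C)=C/COC(C)=O | intermediate
10 | propargyl alcohol | C#CCO | starting material
11 | (E)-alkenylalane O-aluminate from carboalumination (not isolated) | C[Al](C)OC/C(C)=C/[Al](C)C | intermediate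
12 | (E)-3-iodo-2-methylprop-2-en-1-ol | OC/C(C)=C/I | intermediate
13 | (E)-3-iodo-2-methylprop-2-enal | O=C/C(C)=C/I | intermediate
14 | vinylmagnesium bromide | C=C[Mg]Br | starting material
15 | (1E)-1-iodo-2-methylpenta-1,4-dien-3-ol (racemic) | C=CC(O)/C(C)=C/I | intermediate
16 | triethyl{[(1E)-1-iodo-2-methylpenta-1,4-dien-3-yl]oxy}silane (racemic) | C=CC(O[Si](CC)(CC)CC)/C(C)=C/I | intermediate
17 | (E)-alkenyllithium from 16 (not isolated) | C=CC(O[Si](CC)(CC)CC)/C(C)=C/[Li] | intermediate
18 | triethyl{[(1E)-2-methyl-1-(tributylstannyl)penta-1,4-dien-3-yl]oxy}silane (racemic) | C=CC(O[Si](CC)(CC)CC)/C(C)=C/[Sn](CCCC)(CCCC)CCCC | intermediate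
19 | (4E,7E,11S,12R)-12-hydroxy-4,8,12-trimethyl-3-(triethylsilyloxy)hexadeca-1,4,7,15-tetraen-11-yl acetate (both C3 epimers) | C=CC(O[Si](CC)(CC)CC)/C(C)=C/C/C=C(\C)CC[C@H](OC(C)=O)[C@](C)(O)CCC=C | intermediate
20 | (1E,4E,7E,11S,12R)-12-hydroxy-4,8,12-trimethyl-3-(triethylsilyloxy)cyclotetradeca-1,4,7-trien-11-yl acetate (both C3 epimers) | O[C@]1(C)CC/C=C/C(O[Si](CC)(CC)CC)/C(C)=C/C/C=C(\C)CC[C@@H]1OC(C)=O | intermediate
21 | 3-(trimethylsilyl)propynoic acid | C[Si](C)(C)C#CC(=O)O | starting material
22 | 3-(trimethylsilyl)propynoyl chloride (not isolated) | C[Si](C)(C)C#CC(=O)Cl | intermediate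
23 | C12 3-(trimethylsilyl)propynoate of 20 (both C3 epimers) | C[Si](C)(C)C#CC(=O)O[C@]1(C)CC/C=C/C(O[Si](CC)(CC)CC)/C(C)=C/C/C=C(\C)CC[C@@H]1OC(C)=O | intermediate
24 | (1E,4E,7E,11S,12R)-11-acetoxy-3-hydroxy-4,8,12-trimethylcyclotetradeca-1,4,7-trien-12-yl propynoate, key-step precursor (both C3 epimers) | C#CC(=O)O[C@]1(C)CC/C=C/C(O)/C(C)=C/C/C=C(\C)CC[C@@H]1OC(C)=O | intermediate
25 | C2=C3 dienol of 26 (enol geometry depends on the C3 epimer; not isolated) | C=C1C(=O)O[C@]2(C)CC[C@@H]1C=C(O)/C(C)=C/C/C=C(\C)CC[C@@H]2OC(C)=O | intermediate
26 | 3-oxo analogue of the target, (1R,11S,12R) | C=C1C(=O)O[C@]2(C)CC[C@@H]1CC(=O)/C(C)=C/C/C=C(\C)CC[C@@H]2OC(C)=O | intermediate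
27 | target, (1R,3R,11S,12R) | C=C1C(=O)O[C@]2(C)CC[C@@H]1C[C@@H](O)/C(C)=C/C/C=C(\C)CC[C@@H]2OC(C)=O | target

**Step count**
Total: 18 steps. Longest linear sequence: 13 steps (steps 1–7 and 13–18, from farnesyl acetate).

**Steps most likely to fail**

1. Step 17.
   - What may go wrong: the ruthenacycle may not form, because the ester has to leave its favoured rotamer and a seven-membered ring has to close. Redox isomerisation or ionisation of the doubly allylic alcohol may then win, or the facial selectivity at C1 may be poor.
   - Fallback: it uses known chemistry, sets out from 20 and comes back at 26.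
   - Carbodiimide coupling of 20 with diethylphosphonoacetic acid (DCC, cat. DMAP, CH2Cl2) runs through a ketene-like acyl donor that suits hindered alcohols. It gives the C12 diethylphosphonoacetate F1.
   - HF·pyridine in THF frees the C3 allylic alcohol F2, and MnO2 oxidises it to the cross-conjugated C1=C2/C4=C5 dienone F3.
   - Base (DBU/LiCl, MeCN, high dilution) brings about a reversible transannular Michael addition of the phosphonoacetate carbon to C1. The tether allows only this position, and the more stable trans-bridged α-phosphono lactone F4 should result.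
   - Horner–Wadsworth–Emmons methylenation of F4 with aqueous formaldehyde and K2CO3 in THF installs C15=C17 and gives 26.

2. Step 14.
   - What may go wrong: oligomerisation may compete with ring closure, and the geometry of the new C1=C2 alkene may be poorly controlled in the macrocycle.
   - Fallback: it exchanges the roles of the two unions, sets out from 9 and 18 and comes back at 20.
   - Intermolecular cross-metathesis of the terminal alkene of 9 with the vinyl carbinol ether of 18 (Hoveyda–Grubbs second-generation catalyst, CH2Cl2, 40 °C) sets C1=C2 in an open chain, where the branched allylic partner enforces E geometry and isomers are easily separated. The product is the stannyl allylic acetate F5.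
   - The ring is then closed at C5–C6 by an intramolecular allyl–vinyl Stille coupling (Pd(dba)2, LiCl, DMF, slow addition, high dilution), which gives 20.

3. Step 15.
   - What may go wrong: acylation of the hindered tertiary carbinol inside the macrocycle may stall, and long reaction times invite loss of the TES group.
   - Fallback: it changes the mode of activation and the order of events, sets out from 9 and 21 and comes back at 23.
   - DCC dehydrates 21 to 3-(trimethylsilyl)propynoic anhydride F6.
   - F6 acylates the tertiary alcohol of acyclic 9 under Lewis acid catalysis (Sc(OTf)3, MeCN, −20 °C). This activation is possible only at this stage, because no ionisable doubly allylic ether is present yet. The product is the acyclic C12 alkynoate F7.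
   - Coupling of F7 with 18 under the conditions of step 13 gives the tetraene alkynoate F8.
   - Ring-closing metathesis of F8 as in step 14, in which the silyl-capped, electron-poor alkyne should stay out of metathesis, gives 23.

**Further compounds**
F1 | step 17 | C12 diethylphosphonoacetate of 20 (both C3 epimers) | CCOP(=O)(OCC)CC(=O)O[C@]1(C)CC/C=C/C(O[Si](CC)(CC)CC)/C(C)=C/C/C=C(\C)CC[C@@H]1OC(C)=O
F2 | step 17 | C3 allylic alcohol from F1 (both C3 epimers) | CCOP(=O)(OCC)CC(=O)O[C@]1(C)CC/C=C/C(O)/C(C)=C/C/C=C(\C)CC[C@@H]1OC(C)=O
F3 | step 17 | cross-conjugated C1=C2/C4=C5 dienone phosphonoacetate | CCOP(=O)(OCC)CC(=O)O[C@]1(C)CC/C=C/C(=O)/C(C)=C/C/C=C(\C)CC[C@@H]1OC(C)=O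
F4 | step 17 | α-(diethoxyphosphoryl) seven-membered lactone, 3-ketone (C15 epimers) | CCOP(=O)(OCC)C1C(=O)O[C@]2(C)CC[C@@H]1CC(=O)/C(C)=C/C/C=C(\C)CC[C@@H]2OC(C)=O
F5 | step 14 | open-chain (1E)-cross-metathesis product with C5 stannane and C6 allylic acetate (both C3 epimers) | CCCC[Sn](CCCC)(CCCC)/C=C(\C)C(O[Si](CC)(CC)CC)/C=C/CC[C@@](C)(O)[C@@H](OC(C)=O)CC/C(C)=C/COC(C)=O
F6 | step 15 | 3-(trimethylsilyl)propynoic anhydride | C[Si](C)(C)C#CC(=O)OC(=O)C#C[Si](C)(C)C
F7 | step 15 | acyclic C12 3-(trimethylsilyl)propynoate of 9 | C=CCC[C@@](C)(OC(=O)C#C[Si](C)(C)C)[C@@H](OC(C)=O)CC/C(C)=C/COC(C)=O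
F8 | step 15 | C12 3-(trimethylsilyl)propynoate of tetraene 19 (both C3 epimers) | C=CC(O[Si](CC)(CC)CC)/C(C)=C/C/C=C(\C)CC[C@H](OC(C)=O)[C@](C)(OC(=O)C#C[Si](C)(C)C)CCC=C
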